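**Retrosynthetic overview**

1. Feature: in target 17 the benzene ring carries the C1 carboxyl between C2–OH and C6–CH2, with C4–OMe para to C1. This is the pattern of a 4-alkoxy-6-methyl-2-pyrone-5-carboxylate (pyrone C5, C4, C6 become arene C1, C2, C6) once a ketene acetal supplies arene C4(OMe) and C5(H).
2. 17 ⇒ 14 by ester hydrolysis and chelation-directed O-demethylation; 14 ⇒ arene 9 + Weinreb amide 11 across the benzylic CH2–C(=O) bond (lateral lithiation).
3. 9 ⇒ pyrone 5 + 1,1-dimethoxyethene 6: Diels–Alder addition, then loss of CO2 and MeOH (arene bonds C5–C6 and C3–C4).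
4. 5 ⇒ methyl acetoacetate 1 + malonyl dichloride 2, then O-methylation. Ring order: the 2-pyrone ring first (step 1), then the benzene ring that replaces it (step 3).

Key step: step 3

Remark: the target has no stereocentre; the few chiral species on the way are transient racemates and need no control.

**Route**

Step 1
Reactants: 1 methyl acetoacetate; 2 malonyl dichloride
Product: 4 methyl 4-hydroxy-6-methyl-2-oxo-2H-pyran-5-carboxylate, via C-acylated acyl chloride 3 (not isolated)
Conditions: 2 (1.05 equiv), dry CH2Cl2, 0 °C to rt, then 40 °C under a slow N2 purge until HCl evolution stops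
Reagents that add atoms: none
Why: Malonyl dichloride/β-keto ester pyrone annulation, in which the enol of 1 is C-acylated at its α-carbon to 3, the acetyl enol oxygen then closes onto the second acyl chloride (enol lactonisation to a six-membered ring) and the ring tautomerises to the 4-hydroxy-2-pyrone while HCl leaves as gas.

Step 2
Reactants: 4 methyl 4-hydroxy-6-methyl-2-oxo-2H-pyran-5-carboxylate
Product: 5 methyl 4-methoxy-6-methyl-2-oxo-2H-pyran-5-carboxylate
Conditions: Me2SO4 (1.2 equiv), K2CO3 (1.5 equiv), acetone, reflux
Reagents that add atoms: dimethyl sulfate, COS(=O)(=O)OC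
Why: Williamson-type O-alkylation of the vinylogous acid, the K2CO3-derived pyronate being methylated on the C4 oxygen by the hard electrophile as is usual for 4-hydroxy-6-methyl-2-pyrones.

Step 3
Reactants: 5 methyl 4-methoxy-6-methyl-2-oxo-2H-pyran-5-carboxylate; 6 1,1-dimethoxyethene
Product: 9 methyl 2,4-dimethoxy-6-methylbenzoate, via bridged lactone adduct 7 (not isolated), via cyclohexadiene ketal 8 (not isolated)
Conditions: 6 (5 equiv), toluene, trace Et3N, 140 °C, sealed tube; concentrate; then cat. p-TsOH, CH2Cl2, rt to complete MeOH loss
Reagents that add atoms: none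
Why: Pyrone 5 is an electron-poor diene (lactone carbonyl plus C5 ester) and ketene acetal 6 an electron-rich dienophile, so an inverse-electron-demand Diels–Alder reaction is expected, with the nucleophilic CH2 of 6 bonding to pyrone C6 and the acetal carbon to pyrone C3, probably in a strongly asynchronous way. The carbocycle is closed by this intermolecular [4+2] cycloaddition (both new ring bonds in one operation) to give bridged lactone 7, which loses CO2 by retro-Diels–Alder reaction to cyclohexadiene ketal 8, and 1,2-elimination of methanol (thermal, completed by the trace of acid) aromatises 8 to 9. The closest known reaction type is the cycloaddition of alkyl coumalates (2-pyrone-5-carboxylates) with ketene acetals, which gives 4-alkoxybenzoates with loss of CO2 and alcohol. No stereocentre is created in 9, the two bridgehead centres of 7 being erased in the cycloreversion. The selectivity needed is regiochemical, the new methoxy-bearing carbon must finish para to the ester carbon, and it is secured by the matched polarisation of the partners: the largest acceptor coefficient of 5 lies at C6 (β to the ester, δ to the lactone carbonyl) and the largest donor coefficient of 6 at its CH2. The 4-methoxy donor and the 6-methyl group make 5 less reactive than a plain coumalate, which is why an excess of 6 and sealed-tube heating are specified.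

Step 4
Reactants: 10 dodecanoyl chloride
Product: 11 N-methoxy-N-methyldodecanamide
Conditions: MeNHOMe·HCl (1.1 equiv), Et3N (2.2 equiv), CH2Cl2, 0 °C to rt
Reagents that add atoms: N,O-dimethylhydroxylamine hydrochloride, CNOC.Cl
Why: Schotten–Baumann-type N-acylation gives the Weinreb amide, chosen so that the later carbanion acylation stops at the ketone.

Step 5
Reactants: 9 methyl 2,4-dimethoxy-6-methylbenzoate; 11 N-methoxy-N-methyldodecanamide
Product: 14 methyl 2,4-dimethoxy-6-(2-oxotridecyl)benzoate, via benzylic lithium species 12 (not isolated), via lithium hemiaminal alkoxide 13 (not isolated)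
Conditions: LiN(iPr)2 (2.1 equiv), THF, −78 °C; then 11 (1.1 equiv), −78 to −40 °C; AcOH quench at −78 °C, then water
Reagents that add atoms: none
Why: Lateral (benzylic) lithiation of the ortho-toluate followed by Weinreb ketone synthesis, in which the ester-conjugated CH3 is the most acidic site, the two ortho substituents shield the ester from self-condensation at −78 °C, and the chelated tetrahedral adduct 13 releases the ketone only on quench so that no over-addition occurs.

Step 6
Reactants: 14 methyl 2,4-dimethoxy-6-(2-oxotridecyl)benzoate
Product: 16 methyl 2-hydroxy-4-methoxy-6-(2-oxotridecyl)benzoate, via aryloxydichloroborane 15 (not isolated)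
Conditions: BCl3 (1 M in CH2Cl2, 2.5 equiv), CH2Cl2, −78 to 0 °C; then ice-water
Reagents that add atoms: none
Why: Chelation-controlled Lewis-acid ether cleavage, in which BCl3 is held between the ester carbonyl and the ortho methoxy oxygen so that chloride demethylates only that ether (SN2 at CH3) while the C4 methoxy group, which cannot chelate, is kept at or below 0 °C.

Step 7
Reactants: 16 methyl 2-hydroxy-4-methoxy-6-(2-oxotridecyl)benzoate
Product: 17 2-hydroxy-4-methoxy-6-(2-oxotridecyl)benzoic acid
Conditions: KOH (4 M aq., 10 equiv), EtOH, 80 °C, N2; then 1 M HCl, 0 °C, to pH 2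
Reagents that add atoms: potassium hydroxide, [K+].[OH-]; water, O
Why: Saponification (acyl–oxygen cleavage by hydroxide) of the hindered salicylate with excess base under N2, followed by cold acidification so that the keto acid is liberated without lactonisation to the isocoumarin or decarboxylation.

**Compound list**

1 | methyl acetoacetate (methyl 3-oxobutanoate) | CC(=O)CC(=O)OC | starting material
2 | malonyl dichloride (propanedioyl dichloride) | O=C(Cl)CC(=O)Cl | starting material
3 | methyl 2-acetyl-5-chloro-3,5-dioxopentanoate (enolised methine, no configuration) | COC(=O)C(C(C)=O)C(=O)CC(=O)Cl | intermediate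
4 | methyl 4-hydroxy-6-methyl-2-oxo-2H-pyran-5-carboxylate | COC(=O)C1=C(C)OC(=O)C=C1O | intermediate
5 | methyl 4-methoxy-6-methyl-2-oxo-2H-pyran-5-carboxylate | COC(=O)C1=C(C)OC(=O)C=C1OC | intermediate
6 | 1,1-dimethoxyethene | C=C(OC)OC | starting material
7 | methyl 5,8,8-trimethoxy-1-methyl-3-oxo-2-oxabicyclo[2.2.2]oct-5-ene-6-carboxylate (racemic; bridgeheads fixed relative to each other by the bicycle) | O=C1OC2(C)CC(OC)(OC)C1C(OC)=C2C(=O)OC | intermediate
8 | methyl 4,4,6-trimethoxy-2-methylcyclohexa-1,5-diene-1-carboxylate | COC(=O)C1=C(C)CC(OC)(OC)C=C1OC | intermediate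
9 | methyl 2,4-dimethoxy-6-methylbenzoate | COC(=O)c1c(C)cc(OC)cc1OC | intermediate
10 | dodecanoyl chloride | CCCCCCCCCCCC(=O)Cl | starting material
11 | N-methoxy-N-methyldodecanamide | CCCCCCCCCCCC(=O)N(C)OC | intermediate
12 | [3,5-dimethoxy-2-(methoxycarbonyl)benzyl]lithium | [Li]Cc1cc(OC)cc(OC)c1C(=O)OC | intermediate
13 | lithium 1-[3,5-dimethoxy-2-(methoxycarbonyl)phenyl]-2-[methoxy(methyl)amino]tridecan-2-olate (racemic) | [Li]OC(CCCCCCCCCCC)(Cc1cc(OC)cc(OC)c1C(=O)OC)N(C)OC | intermediate
14 | methyl 2,4-dimethoxy-6-(2-oxotridecyl)benzoate | CCCCCCCCCCCC(=O)Cc1cc(OC)cc(OC)c1C(=O)OC | intermediate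
15 | methyl 2-[(dichloroboranyl)oxy]-4-methoxy-6-(2-oxotridecyl)benzoate | CCCCCCCCCCCC(=O)Cc1cc(OC)cc(OB(Cl)Cl)c1C(=O)OC | intermediate
16 | methyl 2-hydroxy-4-methoxy-6-(2-oxotridecyl)benzoate | CCCCCCCCCCCC(=O)Cc1cc(OC)cc(O)c1C(=O)OC | intermediate
17 | 2-hydroxy-4-methoxy-6-(2-oxotridecyl)benzoic acid | CCCCCCCCCCCC(=O)Cc1cc(OC)cc(O)c1C(=O)O | target

**Step count**

Total: 7 steps. Longest linear sequence: 6 steps (steps 1, 2, 3, 5, 6, 7); step 4 is a one-step side branch.

**Steps most likely to fail, each with a fallback**

Step 3 (key cycloaddition). The 4-methoxy group donates into the diene and the 6-methyl group hinders the carbon that must take the CH2 terminus, so the cycloaddition may be slow. Thermal oligomerisation of the ketene acetal, and its consumption by the liberated methanol, may then outrun ring formation. Fallback: sets out from 1 and returns at 9, building the arene by condensation and aromatisation instead of cycloaddition. Michael addition of 1 to methyl crotonate and Claisen ring closure in the same flask (NaOMe, MeOH, reflux) should give methyl 2-methyl-4,6-dioxocyclohexane-1-carboxylate F1. Br2 (3 equiv) in AcOH dehydrogenates and ring-brominates it to methyl 3,5-dibromo-2,4-dihydroxy-6-methylbenzoate F2. Hydrogenolysis (H2, Pd/C, NaOAc, MeOH) gives methyl 2,4-dihydroxy-6-methylbenzoate F3. Double O-methylation (Me2SO4, K2CO3, acetone, reflux) then gives 9.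

Step 7 (final saponification). Hydroxide attack on the doubly ortho-substituted ester is slowed further by the neighbouring phenoxide. Under the forcing conditions the benzylic ketone enolate may lactonise or condense onto the ester or autoxidise, and the electron-rich salicylic acid may lose CO2 on acidification. Fallback: sets out from 9 and returns at 17. The ester is saponified while neither ketone nor free phenol is present (KOH, aqueous DMSO, 90 °C) to give 2,4-dimethoxy-6-methylbenzoic acid F4. Double deprotonation with LiN(iPr)2 (2.2 equiv, THF, −78 to 0 °C) and acylation with 11 at −78 °C should give 2,4-dimethoxy-6-(2-oxotridecyl)benzoic acid F5 after an AcOH quench. BCl3 (CH2Cl2, −78 to 0 °C) then cleaves only the methyl ether next to the carboxyl group and gives 17.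

Step 1 (pyrone annulation). Competing O-acylation, self-condensation of malonyl dichloride under the HCl it generates and tar formation may leave little of the 1:1 condensation product. Fallback: sets out from 1 and returns at 4, forming the two bonds in separate operations. C-Acylation of the magnesium enolate of 1 (MgCl2, pyridine, CH2Cl2, 0 °C to rt) with methyl 3-chloro-3-oxopropanoate gives dimethyl 2-acetyl-3-oxopentanedioate F6. Enol lactonisation in cold concentrated H2SO4, with loss of methanol, closes the pyrone ring and gives 4.

**Further compounds**

F1 | step 3 | methyl 2-methyl-4,6-dioxocyclohexane-1-carboxylate (racemic, enolisable centres) | COC(=O)C1C(C)CC(=O)CC1=O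
F2 | step 3 | methyl 3,5-dibromo-2,4-dihydroxy-6-methylbenzoate | COC(=O)c1c(C)c(Br)c(O)c(Br)c1O
F3 | step 3 | methyl 2,4-dihydroxy-6-methylbenzoate | COC(=O)c1c(C)cc(O)cc1O
F4 | step 7 | 2,4-dimethoxy-6-methylbenzoic acid | COc1cc(C)c(C(=O)O)c(OC)c1
F5 | step 7 | 2,4-dimethoxy-6-(2-oxotridecyl)benzoic acid | CCCCCCCCCCCC(=O)Cc1cc(OC)cc(OC)c1C(=O)O
F6 | step 1 | dimethyl 2-acetyl-3-oxopentanedioate | COC(=O)CC(=O)C(C(C)=O)C(=O)OC
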